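**Plan**
- Retrosynthesis: the two masking bonds are cut first (sulfate O–CH2CCl3 and 3′-O–CH2Ph), then the C2–C1′ bond between the γ-pyrone ring and the B ring, last the 7-O–S bond.
- Forward: the A/C bicycle is bought intact as 5,7-dihydroxychromone. Its 7-OH is sulfurylated as the neutral 2,2,2-trichloroethyl (TCE) sulfate diester, the B ring is attached at C2 by aerobic C–H arylation, then one global unmasking and a proton exchange follow.
- Enabling feature: the unsubstituted C2–H of the pyrone ring. C2 is the β-carbon of the O1–C2=C3–C4=O vinylogous ester, so an aryl–Pd species delivers its aryl group to C2 and loss of the C2–H re-forms the pyrone; no halogen or metal has to be installed on the chromone.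
- The TCE group serves as 7-O protection and as the masked sulfate. The 5-OH stays free, chelated to C4=O. The 3′-OH is carried as a benzyl ether that leaves in the same operation as the TCE group.
- Stereochemistry: the target is achiral and no stereocentre is created at any point.

Key step: step 2

Remark: the target has no stereogenic element, so there is no enantiomer to control; it is drawn as the free hydrogen sulfate and is delivered in that protonation state from its ammonium salt.

**Step 1**
Reactants: 1 5,7-dihydroxy-4H-chromen-4-one (5,7-dihydroxychromone)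
Product: 2 5-hydroxy-4-oxo-4H-chromen-7-yl 2,2,2-trichloroethyl sulfate
Conditions: Cl3CCH2OSO2Cl (1.05 equiv), Et3N (1.2 equiv), DMAP (10 mol %), THF, 0 °C to rt
Reagents that add atoms: 2,2,2-trichloroethyl chlorosulfate, ClS(=O)(=O)OCC(Cl)(Cl)Cl
Why: DMAP-catalysed sulfuryl transfer from a chlorosulfate ester to a phenol should occur only at the 7-OH, the more acidic and unhindered phenol para to the C4 carbonyl, because the 5-OH is locked in a six-membered hydrogen bond to C4=O; one equivalent of reagent at low temperature limits over-reaction and keeps the C2-unsubstituted pyrone intact.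

**Step 2**
Reactants: 2 5-hydroxy-4-oxo-4H-chromen-7-yl 2,2,2-trichloroethyl sulfate; 3 [3-(benzyloxy)-4-methoxyphenyl]boronic acid
Product: 4 2-[3-(benzyloxy)-4-methoxyphenyl]-5-hydroxy-4-oxo-4H-chromen-7-yl 2,2,2-trichloroethyl sulfate
Conditions: 3 (2 equiv), Pd(TFA)2 (10 mol %), 5-nitro-1,10-phenanthroline (20 mol %), O2 (1 atm), DMSO, 80 °C
Reagents that add atoms: none
Why: Aryl transfer from boron to Pd(II) is followed by syn-carbopalladation of the C2=C3 bond of the γ-pyrone, with the aryl group going to C2 (the β-carbon of the C4 enone) and Pd to C3; the C3 palladium enolate equilibrates through its O-bound form, which allows syn β-hydride elimination of the C2–H to restore the pyrone, and the resulting Pd(0) is reoxidised by O2. The closest known reaction type is the aerobic oxidative boron-Heck arylation of chromones to flavones, together with Pd(II)-catalysed conjugate addition of arylboronic acids to chromones; any flavanone formed by protonation of the enolate should be funnelled to the flavone by Pd(II)/O2 dehydrogenation under the same conditions. No ring is closed and no stereocentre is formed; the step joins the preformed A/C bicycle to the B ring at the final oxidation level. The selectivity needed is C2 over C3 arylation, secured by the polarisation of the vinylogous ester, since Heck-type insertion places the aryl group on the β-carbon whereas C3 reacts only by electrophilic palladation, which an aryl–Pd species does not undergo. Chemoselectivity should follow from the substrate: the TCE sulfate diester and the benzyl ether offer no bond that Pd(II)/O2 activates, the 5-OH is tied up in its hydrogen bond to C4=O, and the B-ring pattern (C1′ para to OMe, meta to OBn) is fixed by the position of boron in 3. Excess 3 offsets homocoupling and protodeboronation.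

**Step 3**
Reactants: 4 2-[3-(benzyloxy)-4-methoxyphenyl]-5-hydroxy-4-oxo-4H-chromen-7-yl 2,2,2-trichloroethyl sulfate
Product: 5 ammonium 5-hydroxy-2-(3-hydroxy-4-methoxyphenyl)-4-oxo-4H-chromen-7-yl sulfate
Conditions: 10% Pd/C, HCO2NH4 (excess), MeOH, rt; C18 reversed-phase chromatography (H2O/MeOH)
Reagents that add atoms: ammonium formate, [NH4+].[O-]C=O (supplies the ammonium counter-ion)
Why: Catalytic transfer hydrogenolysis cleaves the benzyl ether, and Pd(0) insertion into a C–Cl bond of the trichloroethyl group followed by β-elimination expels the sulfate monoester (the reductive fragmentation on which the TCE sulfate protecting group rests), while the aryl sulfate anion and the C2=C3 bond of the conjugated γ-pyrone should not be reduced under these mild conditions.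

**Step 4**
Reactants: 5 ammonium 5-hydroxy-2-(3-hydroxy-4-methoxyphenyl)-4-oxo-4H-chromen-7-yl sulfate
Product: 6 5-hydroxy-2-(3-hydroxy-4-methoxyphenyl)-4-oxo-4H-chromen-7-yl hydrogen sulfate (luteolin 4′-methyl ether 7-sulfate)
Conditions: Dowex 50WX8 (H+ form), H2O/MeOH, 0 °C; freeze-drying
Reagents that add atoms: none
Why: Cation exchange on a strong-acid resin swaps NH4+ for H+ and should deliver the free aryl hydrogen sulfate; low temperature, short contact time and immediate freeze-drying limit acid-catalysed loss of the sulfate from the strongly acidic product.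

**Compound list**
1 | 5,7-dihydroxy-4H-chromen-4-one (5,7-dihydroxychromone) | O=c1ccoc2cc(O)cc(O)c12 | starting material
2 | 5-hydroxy-4-oxo-4H-chromen-7-yl 2,2,2-trichloroethyl sulfate | O=c1ccoc2cc(OS(=O)(=O)OCC(Cl)(Cl)Cl)cc(O)c12 | intermediate
3 | [3-(benzyloxy)-4-methoxyphenyl]boronic acid | COc1ccc(B(O)O)cc1OCc1ccccc1 | starting material
4 | 2-[3-(benzyloxy)-4-methoxyphenyl]-5-hydroxy-4-oxo-4H-chromen-7-yl 2,2,2-trichloroethyl sulfate | COc1ccc(-c2cc(=O)c3c(O)cc(OS(=O)(=O)OCC(Cl)(Cl)Cl)cc3o2)cc1OCc1ccccc1 | intermediate
5 | ammonium 5-hydroxy-2-(3-hydroxy-4-methoxyphenyl)-4-oxo-4H-chromen-7-yl sulfate | COc1ccc(-c2cc(=O)c3c(O)cc(OS(=O)(=O)[O-])cc3o2)cc1O.[NH4+] | intermediate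
6 | 5-hydroxy-2-(3-hydroxy-4-methoxyphenyl)-4-oxo-4H-chromen-7-yl hydrogen sulfate (luteolin 4′-methyl ether 7-sulfate) | COc1ccc(-c2cc(=O)c3c(O)cc(OS(=O)(=O)O)cc3o2)cc1O | target

**Total step count:** 4
**Longest linear sequence:** 4 steps (1 → 2 → 4 → 5 → 6); boronic acid 3 is a purchased fragment that enters at step 2.

**Steps most likely to fail**

Step 2. The sequence may stall at the flavanone oxidation level because β-hydride elimination from the palladium enolate is slow. Protodeboronation and homocoupling of the electron-rich boronic acid may outrun insertion. The 5-hydroxy-4-keto chelate may sequester Pd, and the sulfate diester may erode slowly in DMSO at 80 °C. The fallback separates C–C bond formation from oxidation and sets out from 2 and 3. Redox-neutral Pd(II)-catalysed 1,4-addition of 3 to 2 (Pd(TFA)2/2,2′-bipyridine, no oxidant, N2, aqueous 1,2-dichloroethane, 60 °C) should give the racemic flavanone 2-[3-(benzyloxy)-4-methoxyphenyl]-5-hydroxy-4-oxochroman-7-yl 2,2,2-trichloroethyl sulfate F1. Its single stereocentre is of no consequence, because the following dehydrogenation with I2 (cat.) in DMSO at 100 °C removes it again. Any ring-opened 2′-hydroxychalcone is converted by the same reagent, and the route is rejoined at 4.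

Step 3. Stepwise hydrodechlorination of the trichloroethyl group may give di- or monochloroethyl sulfates that no longer fragment, and chloride may poison the catalyst so that debenzylation stays incomplete. The fallback unmasks the two groups one after the other by different mechanisms and sets out from 4. Zinc dust with HCO2NH4 in MeOH at rt (two-electron reductive fragmentation of the TCE ester) should give ammonium 2-[3-(benzyloxy)-4-methoxyphenyl]-5-hydroxy-4-oxo-4H-chromen-7-yl sulfate F2. Hydrogenolysis of its benzyl ether (H2 1 atm, 10% Pd/C, MeOH, rt), now free of organochlorine, rejoins the route at 5.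

Step 1. Sulfuryl transfer may not stop cleanly at the 7-OH, and the base may open the pyrone ring, which is exposed to nucleophiles while C2 is unsubstituted. The fallback postpones the sulfate until C2 carries the aryl group and sets out from 1. Amine-free 7-O-acylation (pivaloyl chloride, K2CO3, acetone, 0 °C) should give 5-hydroxy-4-oxo-4H-chromen-7-yl pivalate F3. Arylation of F3 with 3 under the conditions of step 2 should give 2-[3-(benzyloxy)-4-methoxyphenyl]-5-hydroxy-4-oxo-4H-chromen-7-yl pivalate F4. Methanolysis (K2CO3 cat., MeOH, rt) releases 2-[3-(benzyloxy)-4-methoxyphenyl]-5,7-dihydroxy-4H-chromen-4-one F5. Its 7-OH is then sulfurylated with 2,2,2-trichloroethyl chlorosulfate, Et3N and DMAP in THF on the more robust flavone, and the route is rejoined at 4.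

**Further compounds**
F1 | step 2 | 2-[3-(benzyloxy)-4-methoxyphenyl]-5-hydroxy-4-oxochroman-7-yl 2,2,2-trichloroethyl sulfate (racemic) | COc1ccc(C2CC(=O)c3c(O)cc(OS(=O)(=O)OCC(Cl)(Cl)Cl)cc3O2)cc1OCc1ccccc1
F2 | step 3 | ammonium 2-[3-(benzyloxy)-4-methoxyphenyl]-5-hydroxy-4-oxo-4H-chromen-7-yl sulfate | COc1ccc(-c2cc(=O)c3c(O)cc(OS(=O)(=O)[O-])cc3o2)cc1OCc1ccccc1.[NH4+]
F3 | step 1 | 5-hydroxy-4-oxo-4H-chromen-7-yl pivalate | O=c1ccoc2cc(OC(=O)C(C)(C)C)cc(O)c12
F4 | step 1 | 2-[3-(benzyloxy)-4-methoxyphenyl]-5-hydroxy-4-oxo-4H-chromen-7-yl pivalate | COc1ccc(-c2cc(=O)c3c(O)cc(OC(=O)C(C)(C)C)cc3o2)cc1OCc1ccccc1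
F5 | step 1 | 2-[3-(benzyloxy)-4-methoxyphenyl]-5,7-dihydroxy-4H-chromen-4-one | COc1ccc(-c2cc(=O)c3c(O)cc(O)cc3o2)cc1OCc1ccccc1
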